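A small charge of substrate goes into Friday's run: 0.260 M, about a third of the 0.800 M in Wednesday's run, with the same 1.90 M of reagent.

| flask | substrate | reagent | time |
|---|---|---|---|
| Thursday's | 0.800 M | 0.960 M |  |
| Wednesday's | 0.800 M | 1.90 M |  |
| Friday's | 0.260 M | 1.90 M | 9.0 min |

| run | time / min | [target] / M |
|---|---|---|
| Thursday's run | 0.36 | 0.0043 |
| Thursday's run | 0.80 | 0.0288 |
| Thursday's run | 1.8 | 0.0997 |
| Thursday's run | 4.0 | 0.2461 |
| Thursday's run | 9.0 | 0.3350 |
| Wednesday's run | 0.36 | 0.0017 |
| Wednesday's run | 0.80 | 0.0299 |
| Wednesday's run | 1.8 | 0.0934 |
| Wednesday's run | 4.0 | 0.1825 |
| Wednesday's run | 9.0 | 0.1863 |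

(scatter of a reading: 0.002 M)

* the exponent of [reagent] in the starting rate at the charge of the Thursday's run (at the point where two percent of the substrate have become target)
* target in the Friday's run at 9.0 min, as a share of the substrate charged

- Overall: substrate + reagent -> target.
- Constant volume, constant temperature.
- The analysis sees a species whether free or bound.
- "The second partner" is reagent.
- An order is taken over about fifteen percent of the charge, up and down.

Substrate is the limiting reagent in each flask, so I write its balance in shares of the charge: the share standing as target plus the share in other forms makes one. The quantity to carry is the target share at 9.0 min in Wednesday's run, target over substrate charged, 23.3%. Thursday's run, with less reagent, stands at 41.9%.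

Two readers dispute what this share means. The first sees a molar ceiling set by reagent: from Wednesday's run to Thursday's, target at 9.0 min rises by a factor of 1.80 as reagent falls by a factor of 1.98. Friday's run, at 1.90 M of reagent, then has a ceiling of 0.1863 M, which is 71.7% of its charge. That rule has its ground at 0.800 M of substrate, where both sets of readings were taken.

The second reader, whose view I take, answers that two runs at one substrate charge cannot tell a ceiling from a share. Friday's charge is 13.7% of its reagent, less than the 42.1% in Wednesday's run. Taking the share over unchanged is my assumption, since the readings do not test it, and on that assumption my reckoning for Friday's run is 23.3%, or 0.0606 M of target.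

The forecast stands with the first reader, starts from “the same reagent gives a ceiling of about 0.187 M”, and settles at 47% of Friday's charge, with 0.05 for the exponent.

Friday's run gives 13.5%, and the exponent is 0.20.

    substrate ⇌ intermediate + by-product (0.9180 min⁻¹, 0.1500 M⁻¹ min⁻¹)
    intermediate + reagent → target (0.6060 M⁻¹ min⁻¹)
    target + reagent → side product (0.3006 M⁻¹ min⁻¹)
    substrate + reagent ⇌ idle substrate-reagent adduct, settled at all times (2.470 M⁻¹)

The fit with main steps alone gave 35.6% for Friday's run. Friday's share is 0.579 of the carried 23.3%, which puts it 9.8 percentage points below my reckoning. The balance leaves 86.5% of Friday's charge not standing as target at 9.0 min, against 76.7% in Wednesday's run and 58.1% in Thursday's run.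

(The readings were computed for substances that don't exist; scatter was added.)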